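The stirred two-phase vessel you asked about is cedar, followed so far, and you want a quick number for 6.0 min. Here is the one I commit to.

| setting | cedar | maple | flask |
|---|---|---|---|
| substrate | 0.20 M | 0.20 M | 0.20 M |
| reagent in the second phase | 1.3 equiv | 0.87 equiv | 1.30 equiv |
| remark | the very flask that is asked about, followed so far | run made earlier |  |
| time |  |  | 6.0 min |
| volume of the second phase over the first |  |  | 1.0 |

cedar run (percent of the substrate charged)

| time / s | target / % | substrate / % |
|---|---|---|
| 10.0 | 86.3 | 8.3 |
| 25.0 | 83.1 | 1.9 |
| 50.0 | 73.2 | 0 |
| 80.0 | 59.1 | 0 |
| 120 | 45.6 | 0 |

maple run (percent of the substrate charged)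

| time / min | target / % | substrate / % |
|---|---|---|
| 1.33 | 53.6 | 14.0 |
| 2.50 | 32.1 | 13.1 |
| 4.00 | 17.6 | 13.1 |
| 5.00 | 10.2 | 14.9 |
| 6.00 | 8.4 | 12.1 |

(each reading ± 1 percentage point)

- how much target and product in the second phase together there is at 6.0 min, in percent of the substrate charged
- part of the substrate charged that has reacted at 6.0 min

- what is said of target includes product in the second phase
- in the second phase: reagent in the second phase, product in the second phase; everything else is in the first
- charges count per volume of the first phase; a concentration in a rate is the amount of a species over the volume of its own phase; every rate counts per litre of the first phase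
- the earlier runs hold the two phases in the same ratio of volumes as the flask asked about

1. Maple, with 0.87 equiv of reagent in the second phase, holds substrate near 13.1 %. Cedar, with more, 1.3 equiv, reads 0 % by 50.0 s. So substrate is cedar's limiting reagent, and I put cv at 100 %.

2. With cedar's substrate reading 0 % from 50.0 s on, I read the later fall of target as loss. Its rate of fall over the target present, the loss constant 0.406 /min, comes from the readings at 50.0 s and 120 s.

3. Maple, short of reagent, reads 0.397 /min, about the same, so I carry cedar's value.

4. Target left is the last reading times exp(−constant × elapsed time). From 45.6 % at 120 s, that gives y = 9.00 % at 6.0 min.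

Your hunch, the forecast, says 9.7 % and 100 %, a little above mine on y: “The loss therefore seems independent of reagent”.

The flask gives 8.66 % and 100 %, so my y stands 0.34 percentage points above it.

    reagent in the reaction phase ⇌ reagent in the second phase, rate k1*([reagent in the reaction phase] - [reagent in the second phase]/K1) per volume of the first phase (partition coefficient = 0.370, kL = 0.509 /s)
    substrate + reagent in the reaction phase → target (k = 3.30 /M/s)
    2 reagent in the reaction phase → homo dimer (k = 0.0333 /M/s)
    target ⇌ product in the second phase, rate k4*([target] - [product in the second phase]/K4) per volume of the first phase (partition coefficient = 0.332, kL = 0.0429 /s)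
    target → decomposed product (k = 0.00922 /s)

The loss constant carries on from the flask's own 8.66 % at 6.0 min. The neighbouring flask is the same charge read at 10 min, which is 4.00 min later. Over that stretch target keeps exp(−constant × elapsed time), a fraction of 0.197, and that leaves 1.71 %. The neighbouring flask reads 1.68 %.

(All runs come from a simulation for an exercise, noise included.)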